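## Structural features

The target is an elemane-type sesquiterpenoid (elemanolide locants C1–C15 are used throughout). A cyclohexane C5–C10 is trans-fused across C6–C7 to an α-methylene-γ-butyrolactone (O6–C12, C11=C13). C5 carries a 2-substituted acrylic acid (C4=C3, C15 carboxyl), O8 a tiglate, and the quaternary C10 a methyl group (C14) and a vinyl group (C1=C2). There are five stereocentres: C5, C6, C7 and C8 are contiguous, and C10 is the neighbour of C5. The relations are 5,6-trans, 6,7-trans and 7,8-cis (C4 branch β, O6 α, C11 β, O8 β, C14 β). In the chair the C5, C6 and C7 substituents are equatorial, but O8 is axial and 1,3-syn to the axial C14 methyl. Fragile groups are the two acrylate-type acceptors, the tiglate, and the trans-fused lactone, which can migrate to O8 whenever O8 is a free alkoxide. The real difficulty lies in the vinyl-bearing quaternary C10 next to C5, the axial O8, and the timing of the C13 and C15 oxidation levels. The key step exploits the C6 carbinol with its trans neighbour C5 bearing C4(=C3H2)–C15H3: this is the homoallylic alcohol retron of a type-one carbonyl-ene reaction between a C6 aldehyde and a C5=C4(CH3)2 isobutenyl group on C10.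

## Logic of the disconnections

- **34 ⇒ 33 ⇒ 31 (C15–O bonds).** The acid is traced to the enal and then to the C15 methyl of an isopropenyl group. A free acid or an enal would interfere with enolate chemistry and acylation, so C15 is oxidised last. The forward step must pick C15 among three alkenes and a tiglate.

- **31 ⇒ 29 + 30 (O8–acyl bond).** The tiglate cannot survive lithium amide bases, so it is attached after the methylenation. The demand is acylation of a hindered axial hydroxyl without lactone migration.

- **29 ⇒ 28 ⇒ 24 (C11=C13).** Removing C13 leaves a plain lactone CH2. The forward enolate step then meets only a silyl ether and isolated alkenes.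

- **24 ⇒ 22 ⇒ 21 ⇒ 20 (C8–H and C8–O bonds).** The axial 8β oxygen is traced through the C8 ketone to the equatorial 8α epimer. Two reasons drive this cut:
  - With O8 already β in the open chain, the productive chair of the ring closure would hold O8 axial and syn to C14. The inverted chair, which leads to the wrong C5/C6 pair, would then be competitive.
  - The 8β/C11β pattern is an anti-aldol pattern, whereas 8α is the syn pattern that the imide aldol delivers.
  
  The price is one oxidation and one reduction. The reduction needs hydride delivery anti to the axial C14.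

- **20 ⇒ 19 (O6–C12).** Opening the lactone gives a tert-butyl ester arm on C7 and a free C6 hydroxyl. A tert-butyl ester is chosen over a methyl ester because it resists LiBH4 and premature lactonisation onto O8.

- **19 ⇒ 18 (C5–C6, key step).** One ring and two stereocentres are removed, leaving an open chain with only C7, C8 and C10 set. The forward closure must occur beside the quaternary carbon through a single chair.

- **18 ⇒ 17 ⇒ 16 ⇒ 15 ⇒ 9 + 13 (C7–C8).** A syn-aldol disconnection sets both centres under auxiliary control, independent of the remote C10. The imide then has to be taken to the aldehyde in the presence of the ester.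

- **13 ⇒ 10 + 11 (N–acyl bond).** Both pieces are commercial.

- **9 ⇒ 8 ⇒ 7 ⇒ 6 ⇒ 5 (C5=C4, then redox and lactone opening).** The isobutenyl group comes from a non-enolisable C5 aldehyde and an isopropylidene ylide. C8 is parked as an N-methoxy-N-methyl amide so that the two termini of 5 are differentiated.

- **5 ⇒ 4 ⇒ 1 + 2 (C9–C10).** The quaternary centre is reduced to an asymmetric allylic alkylation of a racemic vinyl epoxide. The forward step needs branched regiochemistry and facial control in one operation.

## Other disconnections considered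

**Alternative 1:** The cut is C7–C8 together with O8–C11. The aldehyde acid A1 would be activated with 2-chloro-1-methylpyridinium iodide and i-Pr2NEt and taken up by homobenzotetramisole as an acylammonium enolate at C7. This adds to the C8 aldehyde, and the aldolate closes the cis β-lactone A2.
- In its favour:
  - It is catalytic and makes C7 and C8 together in the cis relation the target needs, so no inversion at C8 is required. On this point it is better than the chosen plan.
  - Bond formation is remote from C10, so it is equal or better in reactivity.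
- Against it:
  - In A2 the carbonyl on C7 is C11, so C12 and C13 are still missing.
  - The oxygen pattern is reversed (acyl on O8, silyl on O6). The β-lactone must be opened, C11 homologated and methylenated, and the γ-lactone rebuilt on O6.
  - A1 needs C10, C5 and C6 set in an open chain, with the acrylate-bearing C5 beside the quaternary carbon.
  - The catalyst must override the adjacent C6 silyloxy centre.
- Comparison: structurally it solves the 7,8-cis problem directly but leaves two lactone carbons out. Mechanistically it is an ionic, catalyst-controlled double bond formation, against a pericyclic, substrate-controlled closure. In step count the longer endgame outweighs the saved inversion.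

**Alternative 2:** The cut is the C8=C9 bond of a cyclic enol ether. The alkylidene Mo(N-2,6-i-Pr2C6H3)(CHCMe2Ph)[OCMe(CF3)2]2 would join the C8 ethyl enol ether of A3 to one of the two vinyl groups on C10. Ethene is lost, A4 is formed, and C10 becomes stereogenic.
- In its favour:
  - C10 needs no enantioselective construction, which is better than the chosen plan.
  - C8 is sp2 during ring closure, so no axial oxygen is carried through it.
  - Later hydride delivery anti to C14 gives 8β by the same logic as step 16, without a separate oxidation (equal or better).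
  - The trans lactone is already present.
- Against it:
  - The choice between the diastereotopic vinyl groups rests on the bias of C5 alone.
  - Metathesis to a trisubstituted enol ether beside a quaternary carbon is demanding, and the catalyst is air-sensitive.
  - C4 in A4 is an ester carbon, so C3, C15 and C13 must all be added later.
  - A3 itself needs three contiguous centres and an ester-to-enol-ether methylenation.
- Comparison: it is stronger on C10 and on C8, weaker on the C4 and C11 appendages, and overall not shorter.

**Alternative 3:** The cut is C6–C7 plus O6–C12. CrCl2 (divalent chromium) would convert the allylic bromide A5 into an allylchromium that attacks the C6 aldehyde through C7. The alkoxide then closes onto the methyl ester to give A6.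
- In its favour:
  - The carbocycle, C6, C7 and the complete methylene lactone arise in one operation, with C15 already at the acid level.
  - The endgame shrinks to desilylation, acylation and ester cleavage. This is clearly better step economy after the key step.
- Against it:
  - In A5, C5 is α to the aldehyde and attached to the acrylate, so its hydrogen is doubly activated towards epimerisation and migration into conjugation.
  - C5 and C10 must be set in an open chain.
  - Closed transition states of such carboxyallylations tend towards the cis lactone, so trans fusion cannot be taken for granted.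
  - The 8β silyloxy group would be axial and syn to C14 in the productive chair, the same problem that the chosen plan removes by carrying 8α.
  - Chromium is used in stoichiometric excess.
- Comparison: it is the shortest on paper. The chosen plan is safer in precursor stability (C5 is created in the ring-forming step) and in predictable stereocontrol.

Key step: step 12

Remark: the open-chain aldehyde 18 is carried with the C8 silyl ether in the 8α (equatorial, 4S) configuration and with a tert-butyl ester at C12; C8 is inverted after ring closure (steps 14–16).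

**Step 1**
Reactants: 1 2-methyl-2-vinyloxirane (racemic); 2 dimethyl malonate
Product: 4 methyl (4R)-4-methyl-2-oxo-4-vinyloxolane-3-carboxylate (C3 epimers), via hydroxy malonate 3 (not isolated)
Conditions: Pd2(dba)3·CHCl3 (1 mol %), N,N'-[(1R,2R)-cyclohexane-1,2-diyl]bis[2-(diphenylphosphanyl)naphthalene-1-carboxamide] (3 mol %), CH2Cl2, rt; then DBU (10 mol %), rt
Reagents that add atoms: none
Why: Palladium-catalysed asymmetric allylic alkylation run as a dynamic kinetic asymmetric transformation: zerovalent palladium opens racemic 1 to a π-allyl alkoxide that deprotonates 2, the diastereomeric π-allyl complexes interconvert faster than they are attacked, and the ligand pocket with the alkoxide-bound nucleophile directs C–C bond formation to the substituted terminus, setting C10 (the ligand antipode is the one expected by analogy with other soft nucleophiles in this ligand series; its mirror image is used if the sense should be opposite). The gem-disubstituted hydroxy malonate 3 then closes to the five-membered lactone.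

**Step 2**
Reactants: 4
Product: 5 (4S)-4-methyl-4-vinyloxolan-2-one
Conditions: LiCl, H2O, DMSO, 150 °C
Reagents that add atoms: none
Why: Krapcho dealkoxycarbonylation: chloride demethylates the ester and the β-carbonyl carboxylate loses CO2; the neopentyl lactone CH2–O is not attacked and C10 has no acidic hydrogen.

**Step 3**
Reactants: 5
Product: 6 (3S)-3-(hydroxymethyl)-N-methoxy-N,3-dimethylpent-4-enamide
Conditions: MeNHOMe·HCl, Me3Al, CH2Cl2, 0 °C → rt; aqueous potassium sodium tartrate; used crude
Reagents that add atoms: N,O-dimethylhydroxylamine hydrochloride, CNOC.Cl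
Why: Aminolysis of the lactone by the aluminium amide frees the C5 hydroxyl and leaves C8 as an N-methoxy-N-methyl amide that tolerates the ylide of step 5 and can be reduced to the aldehyde. The hydroxy amide is oxidised without delay because it can relactonise.

**Step 4**
Reactants: 6
Product: 7 (3S)-3-formyl-N-methoxy-N,3-dimethylpent-4-enamide
Conditions: DMP (1,1,1-triacetoxy-1,1-dihydro-1,2-benziodoxol-3(1H)-one), CH2Cl2, 0 °C → rt
Reagents that add atoms: none
Why: Periodinane oxidation of the neopentyl primary alcohol; the aldehyde has no α-hydrogen, so C10 cannot epimerise.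

**Step 5**
Reactants: 7
Product: 8 (3S)-N-methoxy-N,3,5-trimethyl-3-vinylhex-4-enamide
Conditions: i-PrPPh3I, n-BuLi, THF, 0 °C; then 7, −78 °C → rt
Reagents that add atoms: isopropyltriphenylphosphonium iodide, CC(C)[P+](c1ccccc1)(c1ccccc1)c1ccccc1.[I-]
Why: Wittig olefination with the non-stabilised isopropylidene ylide installs C4 with both methyl groups (C3 and C15); the aldehyde is not enolisable and should react far faster than the amide at low temperature.

**Step 6**
Reactants: 8
Product: 9 (3S)-3,5-dimethyl-3-vinylhex-4-enal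
Conditions: i-Bu2AlH, THF, −78 °C; aqueous potassium sodium tartrate
Reagents that add atoms: none
Why: One hydride adds to the N-methoxy-N-methyl amide to give a chelated hemiaminal aluminate that releases the aldehyde only on work-up; the isolated alkenes are inert.

**Step 7**
Reactants: 10 4-tert-butoxy-4-oxobutanoic acid; 11 (4R)-4-benzyl-1,3-oxazolidin-2-one
Product: 13 tert-butyl 4-[(4R)-4-benzyl-2-oxo-1,3-oxazolidin-3-yl]-4-oxobutanoate, via mixed anhydride 12 (not isolated)
Conditions: t-BuCOCl, Et3N, THF, −20 °C; then 11, LiCl, −20 °C → rt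
Reagents that add atoms: none
Why: Mixed pivalic anhydride activation and LiCl-assisted N-acylation of the oxazolidinone; attack occurs at the less hindered carbonyl and the tert-butyl ester is untouched.

**Step 8**
Reactants: 9; 13
Product: 15 tert-butyl (3R,4S,6S)-3-{[(4R)-4-benzyl-2-oxo-1,3-oxazolidin-3-yl]carbonyl}-4-hydroxy-6,8-dimethyl-6-vinylnon-7-enoate, via boron enolate 14 (not isolated)
Conditions: Bu2BOTf, i-Pr2NEt, CH2Cl2, 0 °C; then 9, −78 → 0 °C; pH 7 buffer, MeOH, H2O2
Reagents that add atoms: none
Why: Evans syn-aldol: the imide, not the ester, is enolised to the (Z)-boron enolate, and the closed chair transition state with the auxiliary carbonyl turned away delivers the aldehyde to the enolate face remote from the benzyl group. This sets C7 (R) and C8 (S, 8α) under reagent control whatever the remote C10. The tert-butyl ester is too hindered to capture the C8 hydroxyl as a lactone.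

**Step 9**
Reactants: 15
Product: 16 tert-butyl (3R,4S,6S)-3-{[(4R)-4-benzyl-2-oxo-1,3-oxazolidin-3-yl]carbonyl}-4-[(tert-butyldimethylsilyl)oxy]-6,8-dimethyl-6-vinylnon-7-enoate
Conditions: TBSOTf, 2,6-lutidine, CH2Cl2, −78 → 0 °C
Reagents that add atoms: tert-butyldimethylsilyl trifluoromethanesulfonate, CC(C)(C)[Si](C)(C)OS(=O)(=O)C(F)(F)F
Why: Silylation of the secondary alcohol blocks retro-aldol and lactonisation and provides the bulky, poorly chelating C8 ether wanted in step 12.

**Step 10**
Reactants: 16
Product: 17 tert-butyl (3S,4S,6S)-4-[(tert-butyldimethylsilyl)oxy]-3-(hydroxymethyl)-6,8-dimethyl-6-vinylnon-7-enoate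
Conditions: LiBH4, MeOH (1 equiv), THF, 0 °C
Reagents that add atoms: none
Why: Chemoselective hydride cleavage of the imide to the primary alcohol; LiBH4 should leave the tert-butyl ester alone, and auxiliary 11 is recovered.

**Step 11**
Reactants: 17
Product: 18 tert-butyl (3R,4S,6S)-4-[(tert-butyldimethylsilyl)oxy]-3-formyl-6,8-dimethyl-6-vinylnon-7-enoate
Conditions: DMP, pyridine, CH2Cl2, 0 °C
Reagents that add atoms: none
Why: Buffered periodinane oxidation should give the α-branched aldehyde without epimerisation at C7 or loss of the β-silyloxy group; 18 is used directly.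

**Step 12**
Reactants: 18
Product: 19 tert-butyl 2-[(1S,2R,3S,4S,6S)-6-[(tert-butyldimethylsilyl)oxy]-2-hydroxy-4-methyl-3-(prop-1-en-2-yl)-4-vinylcyclohexyl]acetate
Conditions: Me2AlCl (1.1 equiv), CH2Cl2, −78 → −20 °C; aqueous potassium sodium tartrate
Reagents that add atoms: none
Why: Me2AlCl binds the C6 aldehyde oxygen, and C5 of the isobutenyl group bonds to C6 while a hydrogen of a C4 methyl group passes to oxygen through a six-membered array, so the alkene moves to C4=C3 and C15 stays a methyl group (a concerted, asynchronous type-one carbonyl-ene reaction; the aluminium alkoxide then loses methane, which removes the proton source). The closest known reaction type is the Lewis acid-promoted cyclisation of 7-methyloct-6-enals to trans-2-isopropenylcyclohexanols, as in citronellal to isopulegol. The cyclohexane C5–C10 closes at the proximal alkene carbon, 6-exo-trig with respect to the carbonyl, through a chair. That chair is fixed by the centres already present: the C7 arm and the 8α silyloxy group are both equatorial and only C14 on the quaternary C10 is axial, whereas the inverted chair would place C7, C8 and the vinyl group axial. C6 is controlled by the aluminium-bound oxygen taking the equatorial site (an axial one would be 1,3-syn to the axial C14), which gives 6α oxygen trans to the C7 arm. C5 is controlled by the isobutenyl group reacting from the equatorial position, which gives the 5,6-trans relation. The step needs chair selection (secured by the equatorial C7 and C8 groups), reaction of the trisubstituted alkene and not the vinyl group (secured by its nucleophilicity and the six-membered ring), and no chelation of O8 (secured by the bulky silyl ether and one equivalent of a monodentate Lewis acid). The two C4 methyl groups are diastereotopic but give the same isopropenyl group, and the ester and silyl ether should be inert at this temperature.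

**Step 13**
Reactants: 19
Product: 20 (3aS,4S,6S,7S,7aR)-4-[(tert-butyldimethylsilyl)oxy]-6-methyl-7-(prop-1-en-2-yl)-6-vinylhexahydro-1-benzofuran-2(3H)-one
Conditions: camphor-10-sulfonic acid (0.2 equiv), CH2Cl2, rt
Reagents that add atoms: none
Why: Acid-catalysed lactonisation: the equatorial C6 hydroxyl and the equatorial C7 acetate arm close the trans-fused γ-lactone with loss of isobutene; C8 is still silylated, so only O6 can lactonise.

**Step 14**
Reactants: 20
Product: 21 (3aR,4S,6S,7S,7aR)-4-hydroxy-6-methyl-7-(prop-1-en-2-yl)-6-vinylhexahydro-1-benzofuran-2(3H)-one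
Conditions: HF·pyridine, pyridine, THF, 0 °C → rt
Reagents that add atoms: none
Why: Fluoride-assisted desilylation under buffered acidic conditions; no alkoxide is formed, so the acyl group should not migrate from O6 to O8.

**Step 15**
Reactants: 21
Product: 22 (3aS,6S,7S,7aR)-6-methyl-7-(prop-1-en-2-yl)-6-vinylhexahydro-1-benzofuran-2,4-dione
Conditions: DMP, CH2Cl2, 0 °C; used crude
Reagents that add atoms: none
Why: Periodinane oxidation of the equatorial 8α alcohol under non-basic conditions, which spare the β-acyloxy ketone from E1cB opening and C7 from epimerisation; the ketone is reduced at once.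

**Step 16**
Reactants: 22
Product: 24 (3aS,4R,6S,7S,7aR)-6-methyl-7-(prop-1-en-2-yl)-4-[(triethylsilyl)oxy]-6-vinylhexahydro-1-benzofuran-2(3H)-one, via lithium alkoxide 23 (not isolated)
Conditions: LiBH(s-Bu)3, THF, −78 °C; then Et3SiOTf, 2,6-lutidine, −78 → −40 °C
Reagents that add atoms: triethylsilyl trifluoromethanesulfonate, CC[Si](CC)(CC)OS(=O)(=O)C(F)(F)F
Why: The bulky hydride should attack the C8 ketone from the α face, opposite the axial C14 methyl that shields the β face, and so give the axial 8β alkoxide. Trapping it cold as the silyl ether prevents its addition to the lactone carbonyl (migration to the 8,12-lactone) and protects O8 for the enolate step.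

**Step 17**
Reactants: 24
Product: 28 (3aS,4R,6S,7S,7aR)-6-methyl-3-methylidene-7-(prop-1-en-2-yl)-4-[(triethylsilyl)oxy]-6-vinylhexahydro-1-benzofuran-2(3H)-one, via lithium enolate 25 (not isolated), via Mannich base 26 (not isolated), via methiodide 27 (not isolated)
Conditions: LiN(i-Pr)2, THF, −78 °C; CH2=NMe2+ I−, −78 °C → rt; then MeI, rt; then aq. NaHCO3, rt
Reagents that add atoms: dimethyl(methylidene)ammonium iodide, C=[N+](C)C.[I-]
Why: Aminomethylation of the lactone enolate (Mannich-type alkylation with the iminium salt), quaternisation and base-induced elimination give the α-methylene lactone. At this stage the molecule holds no other acidic or electrophilic site, and C7 is not touched.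

**Step 18**
Reactants: 28
Product: 29 (3aR,4R,6S,7S,7aR)-4-hydroxy-6-methyl-3-methylidene-7-(prop-1-en-2-yl)-6-vinylhexahydro-1-benzofuran-2(3H)-one
Conditions: HF·pyridine, pyridine, THF, 0 °C
Reagents that add atoms: none
Why: Acidic fluoride cleaves the triethylsilyl ether without generating the free alkoxide, so neither lactone migration nor conjugate addition of O8 to C13 should be triggered.

**Step 19**
Reactants: 29; 30 (2E)-2-methylbut-2-enoyl chloride (tigloyl chloride)
Product: 31 (3aR,4R,6S,7S,7aR)-6-methyl-3-methylidene-2-oxo-7-(prop-1-en-2-yl)-6-vinyloctahydro-1-benzofuran-4-yl (2E)-2-methylbut-2-enoate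
Conditions: Et3N, DMAP (0.2 equiv), PhMe, 0 → 50 °C
Reagents that add atoms: none
Why: Acyl transfer from the acid chloride through the acylpyridinium ion esterifies the hindered axial 8β hydroxyl; the tiglate is the thermodynamically favoured alkene isomer, so no geometric scrambling is expected.

**Step 20**
Reactants: 31
Product: 33 (3aR,4R,6S,7R,7aR)-6-methyl-3-methylidene-2-oxo-7-(3-oxoprop-1-en-2-yl)-6-vinyloctahydro-1-benzofuran-4-yl (2E)-2-methylbut-2-enoate, via allylic alcohol 32 (not isolated)
Conditions: SeO2 (0.5 equiv), t-BuOOH, CH2Cl2, rt; then MnO2, rt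
Reagents that add atoms: selenium dioxide, O=[Se]=O; tert-butyl hydroperoxide, CC(C)(C)OO
Why: Allylic oxidation by SeO2 (ene reaction, then 2,3-sigmatropic shift) should attack the only electron-rich alkene that has allylic hydrogens, the isopropenyl group, at C15: the tertiary C5–H beside the quaternary carbon is hindered, the vinyl group has no allylic hydrogen, and the conjugated alkenes of the lactone and the tiglate are deactivated. MnO2 then converts the allylic alcohol into the enal.

**Step 21**
Reactants: 33
Product: 34 2-[(3aR,4R,6S,7R,7aR)-6-methyl-3-methylidene-4-{[(2E)-2-methylbut-2-enoyl]oxy}-2-oxo-6-vinyloctahydro-1-benzofuran-7-yl]prop-2-enoic acid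
Conditions: NaClO2, NaH2PO4, 2-methyl-2-butene, t-BuOH/H2O, 0 °C → rt
Reagents that add atoms: sodium chlorite, [Na+].[O-]Cl=O
Why: Pinnick oxidation converts the enal into the acid; the alkene scavenger removes hypochlorous acid, and the lactone, tiglate, vinyl and methylene groups should be inert.

## Compound list

1 | 2-methyl-2-vinyloxirane (racemic) | CC1(C=C)CO1 | starting material
2 | dimethyl malonate | COC(=O)CC(=O)OC | starting material
3 | dimethyl 2-[(2R)-1-hydroxy-2-methylbut-3-en-2-yl]propanedioate | C=C[C@@](C)(CO)C(C(=O)OC)C(=O)OC | intermediate (not isolated)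
4 | methyl (4R)-4-methyl-2-oxo-4-vinyloxolane-3-carboxylate (C3 epimers) | C=C[C@]1(C)C(C(=O)OC)C(=O)OC1 | intermediate
5 | (4S)-4-methyl-4-vinyloxolan-2-one | C=C[C@]1(C)CC(=O)OC1 | intermediate
6 | (3S)-3-(hydroxymethyl)-N-methoxy-N,3-dimethylpent-4-enamide | C=C[C@@](C)(CO)CC(=O)N(C)OC | intermediate
7 | (3S)-3-formyl-N-methoxy-N,3-dimethylpent-4-enamide | C=C[C@](C)(CC(=O)N(C)OC)C=O | intermediate
8 | (3S)-N-methoxy-N,3,5-trimethyl-3-vinylhex-4-enamide | C=C[C@](C)(CC(=O)N(C)OC)C=C(C)C | intermediate
9 | (3S)-3,5-dimethyl-3-vinylhex-4-enal | C=C[C@](C)(CC=O)C=C(C)C | intermediate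
10 | 4-tert-butoxy-4-oxobutanoic acid | CC(C)(C)OC(=O)CCC(=O)O | starting material
11 | (4R)-4-benzyl-1,3-oxazolidin-2-one | O=C1N[C@H](Cc2ccccc2)CO1 | starting material
12 | 4-tert-butoxy-4-oxobutanoic 2,2-dimethylpropanoic anhydride | CC(C)(C)OC(=O)CCC(=O)OC(=O)C(C)(C)C | intermediate (not isolated)
13 | tert-butyl 4-[(4R)-4-benzyl-2-oxo-1,3-oxazolidin-3-yl]-4-oxobutanoate | CC(C)(C)OC(=O)CCC(=O)N1[C@H](Cc2ccccc2)COC1=O | intermediate
14 | tert-butyl (3Z)-4-[(4R)-4-benzyl-2-oxo-1,3-oxazolidin-3-yl]-4-[(dibutylboranyl)oxy]but-3-enoate | CCCCB(CCCC)O/C(N1[C@H](Cc2ccccc2)COC1=O)=C\CC(=O)OC(C)(C)C | intermediate (not isolated)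
15 | tert-butyl (3R,4S,6S)-3-{[(4R)-4-benzyl-2-oxo-1,3-oxazolidin-3-yl]carbonyl}-4-hydroxy-6,8-dimethyl-6-vinylnon-7-enoate | C=C[C@](C)(C[C@H](O)[C@@H](CC(=O)OC(C)(C)C)C(=O)N1[C@H](Cc2ccccc2)COC1=O)C=C(C)C | intermediate
16 | tert-butyl (3R,4S,6S)-3-{[(4R)-4-benzyl-2-oxo-1,3-oxazolidin-3-yl]carbonyl}-4-[(tert-butyldimethylsilyl)oxy]-6,8-dimethyl-6-vinylnon-7-enoate | C=C[C@](C)(C[C@H](O[Si](C)(C)C(C)(C)C)[C@@H](CC(=O)OC(C)(C)C)C(=O)N1[C@H](Cc2ccccc2)COC1=O)C=C(C)C | intermediate
17 | tert-butyl (3S,4S,6S)-4-[(tert-butyldimethylsilyl)oxy]-3-(hydroxymethyl)-6,8-dimethyl-6-vinylnon-7-enoate | C=C[C@](C)(C[C@H](O[Si](C)(C)C(C)(C)C)[C@@H](CC(=O)OC(C)(C)C)CO)C=C(C)C | intermediate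
18 | tert-butyl (3R,4S,6S)-4-[(tert-butyldimethylsilyl)oxy]-3-formyl-6,8-dimethyl-6-vinylnon-7-enoate | C=C[C@](C)(C[C@H](O[Si](C)(C)C(C)(C)C)[C@H](C=O)CC(=O)OC(C)(C)C)C=C(C)C | intermediate
19 | tert-butyl 2-[(1S,2R,3S,4S,6S)-6-[(tert-butyldimethylsilyl)oxy]-2-hydroxy-4-methyl-3-(prop-1-en-2-yl)-4-vinylcyclohexyl]acetate | C=C[C@]1(C)C[C@H](O[Si](C)(C)C(C)(C)C)[C@@H](CC(=O)OC(C)(C)C)[C@H](O)[C@H]1C(C)=C | intermediate
20 | (3aS,4S,6S,7S,7aR)-4-[(tert-butyldimethylsilyl)oxy]-6-methyl-7-(prop-1-en-2-yl)-6-vinylhexahydro-1-benzofuran-2(3H)-one | C=C[C@]1(C)C[C@H](O[Si](C)(C)C(C)(C)C)[C@H]2CC(=O)O[C@@H]2[C@H]1C(C)=C | intermediate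
21 | (3aR,4S,6S,7S,7aR)-4-hydroxy-6-methyl-7-(prop-1-en-2-yl)-6-vinylhexahydro-1-benzofuran-2(3H)-one | C=C[C@]1(C)C[C@H](O)[C@H]2CC(=O)O[C@@H]2[C@H]1C(C)=C | intermediate
22 | (3aS,6S,7S,7aR)-6-methyl-7-(prop-1-en-2-yl)-6-vinylhexahydro-1-benzofuran-2,4-dione | C=C[C@]1(C)CC(=O)[C@H]2CC(=O)O[C@@H]2[C@H]1C(C)=C | intermediate
23 | lithium (3aR,4R,6S,7S,7aR)-6-methyl-2-oxo-7-(prop-1-en-2-yl)-6-vinyloctahydro-1-benzofuran-4-olate | [Li+].C=C[C@]1(C)C[C@@H]([O-])[C@H]2CC(=O)O[C@@H]2[C@H]1C(C)=C | intermediate (not isolated)
24 | (3aS,4R,6S,7S,7aR)-6-methyl-7-(prop-1-en-2-yl)-4-[(triethylsilyl)oxy]-6-vinylhexahydro-1-benzofuran-2(3H)-one | C=C[C@]1(C)C[C@@H](O[Si](CC)(CC)CC)[C@H]2CC(=O)O[C@@H]2[C@H]1C(C)=C | intermediate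
25 | lithium enolate of 24 (C11=C12–O−) | [Li+].C=C[C@]1(C)C[C@@H](O[Si](CC)(CC)CC)[C@H]2C=C([O-])O[C@@H]2[C@H]1C(C)=C | intermediate (not isolated)
26 | 3-[(dimethylamino)methyl] derivative of 24 (C11 epimers) | C=C[C@]1(C)C[C@@H](O[Si](CC)(CC)CC)[C@H]2C(CN(C)C)C(=O)O[C@@H]2[C@H]1C(C)=C | intermediate (not isolated)
27 | trimethylammonium iodide derived from 26 (C11 epimers) | [I-].C=C[C@]1(C)C[C@@H](O[Si](CC)(CC)CC)[C@H]2C(C[N+](C)(C)C)C(=O)O[C@@H]2[C@H]1C(C)=C | intermediate (not isolated)
28 | (3aS,4R,6S,7S,7aR)-6-methyl-3-methylidene-7-(prop-1-en-2-yl)-4-[(triethylsilyl)oxy]-6-vinylhexahydro-1-benzofuran-2(3H)-one | C=C[C@]1(C)C[C@@H](O[Si](CC)(CC)CC)[C@H]2C(=C)C(=O)O[C@@H]2[C@H]1C(C)=C | intermediate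
29 | (3aR,4R,6S,7S,7aR)-4-hydroxy-6-methyl-3-methylidene-7-(prop-1-en-2-yl)-6-vinylhexahydro-1-benzofuran-2(3H)-one | C=C[C@]1(C)C[C@@H](O)[C@H]2C(=C)C(=O)O[C@@H]2[C@H]1C(C)=C | intermediate
30 | (2E)-2-methylbut-2-enoyl chloride | C/C=C(\C)C(Cl)=O | starting material
31 | (3aR,4R,6S,7S,7aR)-6-methyl-3-methylidene-2-oxo-7-(prop-1-en-2-yl)-6-vinyloctahydro-1-benzofuran-4-yl (2E)-2-methylbut-2-enoate | C=C[C@]1(C)C[C@@H](OC(=O)/C(C)=C/C)[C@H]2C(=C)C(=O)O[C@@H]2[C@H]1C(C)=C | intermediate
32 | (3aR,4R,6S,7R,7aR)-7-(3-hydroxyprop-1-en-2-yl)-6-methyl-3-methylidene-2-oxo-6-vinyloctahydro-1-benzofuran-4-yl (2E)-2-methylbut-2-enoate | C=C[C@]1(C)C[C@@H](OC(=O)/C(C)=C/C)[C@H]2C(=C)C(=O)O[C@@H]2[C@H]1C(=C)CO | intermediate (not isolated)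
33 | (3aR,4R,6S,7R,7aR)-6-methyl-3-methylidene-2-oxo-7-(3-oxoprop-1-en-2-yl)-6-vinyloctahydro-1-benzofuran-4-yl (2E)-2-methylbut-2-enoate | C=C[C@]1(C)C[C@@H](OC(=O)/C(C)=C/C)[C@H]2C(=C)C(=O)O[C@@H]2[C@H]1C(=C)C=O | intermediate
34 | 2-[(3aR,4R,6S,7R,7aR)-6-methyl-3-methylidene-4-{[(2E)-2-methylbut-2-enoyl]oxy}-2-oxo-6-vinyloctahydro-1-benzofuran-7-yl]prop-2-enoic acid | C=C[C@]1(C)C[C@@H](OC(=O)/C(C)=C/C)[C@H]2C(=C)C(=O)O[C@@H]2[C@H]1C(=C)C(=O)O | target

## Step count and least certain steps

Total step count: 21. Longest linear sequence: 20 steps (steps 1–6 and 8–21); step 7 is a one-step side branch.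

**Step 12 (key step).** The most likely failure is a slow ring closure. C5 must bond next to the quaternary C10, and the reactive rotamer of the isobutenyl group suffers allylic 1,3-strain. A sluggish reaction would open the way to loss of silanol from the β-silyloxy aldehyde, epimerisation at C7, or stepwise cation chemistry.

Fallback: set out from 7 and make C5 the γ-carbon of an allylsilane, so that the same bond is formed by an intramolecular Hosomi–Sakurai reaction.
- Wittig reaction of 7 with the ylide made from ethyltriphenylphosphonium bromide (n-BuLi, then ICH2SiMe3, then n-BuLi) should give the allylsilane amide F1.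
- i-Bu2AlH reduction gives the allylsilane aldehyde F2.
- The aldol of step 8, through the same enolate 14, gives the aldol adduct F3.
- Silylation as in step 9 gives the silyl ether F4.
- LiBH4 gives the alcohol F5.
- Periodinane oxidation gives the allylsilane aldehyde F6.
- BF3·OEt2 in CH2Cl2 at −78 °C should then close C5–C6 with loss of the silyl group and return to the route at 19.

**Step 1.** The malonate may attack the unsubstituted allyl terminus (linear product), the facial selectivity may be poor, or lactonisation may be incomplete.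

Fallback: set out from 1 with methyl acetoacetate, a β-keto ester pronucleophile, under the same palladium and ligand system.
- The open adduct F7 closes in the flask to the acetyl lactone F8.
- Retro-Claisen deacetylation (NaOMe, MeOH, 0 °C) returns to the route at 5.

**Step 16.** The hydride may lose facial selectivity, the β-acyloxy ketone may open by E1cB, or the C8 alkoxide may attack C12 before it is silylated.

Fallback: set out from 21 and invert C8 by substitution instead of redox.
- Mitsunobu reaction (PPh3, diisopropyl azodicarboxylate, chloroacetic acid) gives the 8β chloroacetate F9.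
- Thiourea and NaHCO3 in EtOH release the 8β-hydroxy lactone F10 without a strong base.
- Et3SiOTf and 2,6-lutidine return to the route at 24.

This displacement has to approach syn to C14 and competes with elimination, so it is held in reserve.

**Step 20.** Chemoselectivity may fail through oxidation of the tiglate γ-methyl group or over-oxidation.

Fallback: set out from 29 and oxidise C15 before the tiglate is present.
- SeO2 and t-BuOOH give the diol F11.
- MnO2, which oxidises only the allylic hydroxyl, gives the hydroxy enal F12.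
- Acylation with 30 as in step 19 returns to the route at 33.

## Further compounds

F1 | step 12 | (3S)-N-methoxy-N,3,5-trimethyl-6-(trimethylsilyl)-3-vinylhex-4-enamide (E/Z mixture) | C=C[C@](C)(CC(=O)N(C)OC)C=C(C)C[Si](C)(C)C
F2 | step 12 | (3S)-3,5-dimethyl-6-(trimethylsilyl)-3-vinylhex-4-enal (E/Z mixture) | C=C[C@](C)(CC=O)C=C(C)C[Si](C)(C)C
F3 | step 12 | tert-butyl (3R,4S,6S)-3-{[(4R)-4-benzyl-2-oxo-1,3-oxazolidin-3-yl]carbonyl}-4-hydroxy-6,8-dimethyl-9-(trimethylsilyl)-6-vinylnon-7-enoate | C=C[C@](C)(C[C@H](O)[C@@H](CC(=O)OC(C)(C)C)C(=O)N1[C@H](Cc2ccccc2)COC1=O)C=C(C)C[Si](C)(C)C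
F4 | step 12 | tert-butyl (3R,4S,6S)-3-{[(4R)-4-benzyl-2-oxo-1,3-oxazolidin-3-yl]carbonyl}-4-[(tert-butyldimethylsilyl)oxy]-6,8-dimethyl-9-(trimethylsilyl)-6-vinylnon-7-enoate | C=C[C@](C)(C[C@H](O[Si](C)(C)C(C)(C)C)[C@@H](CC(=O)OC(C)(C)C)C(=O)N1[C@H](Cc2ccccc2)COC1=O)C=C(C)C[Si](C)(C)C
F5 | step 12 | tert-butyl (3S,4S,6S)-4-[(tert-butyldimethylsilyl)oxy]-3-(hydroxymethyl)-6,8-dimethyl-9-(trimethylsilyl)-6-vinylnon-7-enoate | C=C[C@](C)(C[C@H](O[Si](C)(C)C(C)(C)C)[C@@H](CC(=O)OC(C)(C)C)CO)C=C(C)C[Si](C)(C)C
F6 | step 12 | tert-butyl (3R,4S,6S)-4-[(tert-butyldimethylsilyl)oxy]-3-formyl-6,8-dimethyl-9-(trimethylsilyl)-6-vinylnon-7-enoate | C=C[C@](C)(C[C@H](O[Si](C)(C)C(C)(C)C)[C@H](C=O)CC(=O)OC(C)(C)C)C=C(C)C[Si](C)(C)C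
F7 | step 1 | methyl (3R)-2-acetyl-3-(hydroxymethyl)-3-methylpent-4-enoate (C2 epimers) | C=C[C@@](C)(CO)C(C(C)=O)C(=O)OC
F8 | step 1 | (4R)-3-acetyl-4-methyl-4-vinyloxolan-2-one (C3 epimers) | C=C[C@]1(C)C(C(C)=O)C(=O)OC1
F9 | step 16 | (3aR,4R,6S,7S,7aR)-6-methyl-2-oxo-7-(prop-1-en-2-yl)-6-vinyloctahydro-1-benzofuran-4-yl chloroacetate | C=C[C@]1(C)C[C@@H](OC(=O)CCl)[C@H]2CC(=O)O[C@@H]2[C@H]1C(C)=C
F10 | step 16 | (3aR,4R,6S,7S,7aR)-4-hydroxy-6-methyl-7-(prop-1-en-2-yl)-6-vinylhexahydro-1-benzofuran-2(3H)-one | C=C[C@]1(C)C[C@@H](O)[C@H]2CC(=O)O[C@@H]2[C@H]1C(C)=C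
F11 | step 20 | (3aR,4R,6S,7R,7aR)-4-hydroxy-7-(3-hydroxyprop-1-en-2-yl)-6-methyl-3-methylidene-6-vinylhexahydro-1-benzofuran-2(3H)-one | C=C[C@]1(C)C[C@@H](O)[C@H]2C(=C)C(=O)O[C@@H]2[C@H]1C(=C)CO
F12 | step 20 | 2-[(3aR,4R,6S,7R,7aR)-4-hydroxy-6-methyl-3-methylidene-2-oxo-6-vinyloctahydro-1-benzofuran-7-yl]prop-2-enal | C=C[C@]1(C)C[C@@H](O)[C@H]2C(=C)C(=O)O[C@@H]2[C@H]1C(=C)C=O
A1 | alternative 1 | open-chain C8 aldehyde and C11 acid, 6-O-silyl, tert-butyl acrylate on C5 | C=C[C@](C)(CC=O)[C@H](C(=C)C(=O)OC(C)(C)C)[C@H](CC(=O)O)O[Si](C)(C)C(C)(C)C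
A2 | alternative 1 | cyclohexane-fused cis β-lactone (O8–C11), 6-O-silyl, tert-butyl acrylate on C5 | C=C[C@]1(C)C[C@H]2OC(=O)[C@H]2[C@H](O[Si](C)(C)C(C)(C)C)[C@H]1C(=C)C(=O)OC(C)(C)C
A3 | alternative 2 | trans γ-lactone with C8 ethyl enol ether on C7 and, on C6, the C5 methyl ester carbon bearing the divinyl methyl C10 | C=CC(C)(C=C)[C@H](C(=O)OC)[C@H]1OC(=O)C[C@@H]1C(OCC)=C
A4 | alternative 2 | trans-fused bicyclic lactone with cyclic C8 enol ether, C10 methyl and vinyl, C4 methyl ester | C=C[C@]1(C)C=C(OCC)[C@H]2CC(=O)O[C@@H]2[C@H]1C(=O)OC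
A5 | alternative 3 | open-chain C6 aldehyde with (Z)-2-(bromomethyl)enoate at C7=C11, 8-O-silyl, tert-butyl acrylate on C5 | C=C[C@](C)(C[C@@H](O[Si](C)(C)C(C)(C)C)/C=C(\CBr)C(=O)OC)[C@@H](C=O)C(=C)C(=O)OC(C)(C)C
A6 | alternative 3 | bicyclic α-methylene lactone, 8-O-silyl, tert-butyl ester at C15 | C=C[C@]1(C)C[C@@H](O[Si](C)(C)C(C)(C)C)[C@H]2C(=C)C(=O)O[C@@H]2[C@H]1C(=C)C(=O)OC(C)(C)C
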